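**Plan**

1. Locants: C1=C2 is the E-alkene, C3 the ketone, C4=C5 the Z-alkene with C15H2OH on C4, C6 the lactone O–CH, C7 the other ring-fusion CH, C8 the acyloxy CH, C9 the CH2, C10 the methyl carbinol, C11=C13 the exo-methylene, C12 the lactone carbonyl.
2. Cuts, in retrosynthetic order: the two silyl ethers and C11=C13 (formaldehyde olefination of an alpha-phosphono lactone); the lactone bond C7–C11; the ring bond C3–C4; C1=C2 (Wittig); the ester C–O bonds at O8 and O6; C6–C7 (aldol). What remains is a C7–C10/C1 methyl ketone and a C4–C6/C15 iodo-enal.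
3. Enabling feature: the five lactone atoms C11–C12–O–C6–C7 put C7 in a 1,5 relation to the carbonyl carbon of any ester hung on O6, and C7 is an unbranched CH2 of the ten-membered carbocycle. A carbenoid centred on C11 of a C6 ester can therefore close the whole gamma-lactone ring by inserting into one C7–H bond.
4. Forward order: chain by aldol (C6–C7); C8 and the two esters set; enal by Wittig; ten-membered ring by CrCl2/NiCl2 coupling at C3–C4; oxidation to the dienone; gamma-lactone ring last by rhodium-carbenoid C–H insertion; then methylenation and desilylation.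
5. Stereochemistry: C10 from (S)-2-methylglycidol; C6 from a reagent-controlled boron aldol; C8 by hydroxyl-directed 1,3-anti reduction from O10; C7 from the insertion (trans ring fusion); the side-chain centre from (R)-2-methylbutanoic acid; Z-C4=C5 from directed hydroalumination–iodination; E-C1=C2 from the Wittig step.

Key step: step 19

Remark: (R)-2-methylbutanoic acid is taken as a purchasable single enantiomer; the carbinol carbon C3 formed in the ring closure and C11 of the insertion product arise as epimer mixtures and are drawn without configuration because both centres are removed later; open-chain intermediates are described with the locants above.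

**Route**

Step 1
Reactants: 1 (S)-2-methylglycidol
Product: 2 (R)-2-{[(4-methoxybenzyl)oxy]methyl}-2-methyloxirane
Conditions: NaH, PMBCl, n-Bu4NI (cat.), THF/DMF, 0 °C
Reagents that add atoms: 4-methoxybenzyl chloride, COc1ccc(CCl)cc1
Why: Williamson etherification of the primary alkoxide, kept cold so that Payne-type epoxide migration cannot erode the quaternary centre, which is carried over unchanged from 1 (the descriptor changes from S to R only through the sequence rule).

Step 2
Reactants: 2 PMB-protected epoxide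
Product: 3 (R)-1-[(4-methoxybenzyl)oxy]-2,4-dimethylpent-4-en-2-ol
Conditions: CH2=C(CH3)MgBr, CuI (10 mol %), THF, −30 → 0 °C
Reagents that add atoms: isopropenylmagnesium bromide, CC(=C)[Mg]Br
Why: Copper-catalysed Grignard opening of a 2,2-disubstituted epoxide occurs by SN2 attack at the unhindered CH2 (the future C9), leaves the C10 carbinol centre untouched and brings in C7 and C8 as a masked methyl ketone.

Step 3
Reactants: 3 tertiary alcohol
Product: 4 (R)-1-[(4-methoxybenzyl)oxy]-2,4-dimethyl-2-[(trimethylsilyl)oxy]pent-4-ene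
Conditions: TMSOTf, Et3N, CH2Cl2, −78 → 0 °C
Reagents that add atoms: trimethylsilyl triflate, C[Si](C)(C)OS(=O)(=O)C(F)(F)F
Why: Silylation of the hindered tertiary alcohol with a silyl triflate gives a small, acid-labile ether that shields O10 during enolisation and aldol addition and can be shed under mild acid afterwards.

Step 4
Reactants: 4 TMS ether
Product: 6 (R)-5-[(4-methoxybenzyl)oxy]-4-methyl-4-[(trimethylsilyl)oxy]pentan-2-one, via ozonide 5 (not isolated)
Conditions: O3, CH2Cl2, −78 °C; then PPh3, −78 °C → rt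
Reagents that add atoms: ozone, [O-][O+]=O
Why: Ozonolysis with reductive work-up cleaves the electron-rich 1,1-disubstituted alkene far faster than ozone attacks the anisyl ring and unmasks the C8 methyl ketone.

Step 5
Reactants: 7 but-2-yne-1,4-diol
Product: 8 4-[(triisopropylsilyl)oxy]but-2-yn-1-ol
Conditions: TIPSCl (limiting), imidazole, DMF, 0 °C → rt, diol in threefold excess
Reagents that add atoms: triisopropylsilyl chloride, CC(C)[Si](Cl)(C(C)C)C(C)C
Why: Statistical monosilylation of a symmetric diol used in excess gives the mono-TIPS ether, the unreacted diol being washed out with water.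

Step 6
Reactants: 8 mono-TIPS butynediol
Product: 10 (Z)-3-iodo-4-[(triisopropylsilyl)oxy]but-2-en-1-ol, via cyclic alkenylalanate 9 (not isolated)
Conditions: NaAlH2(OCH2CH2OCH3)2 (Red-Al), THF, 0 °C → rt; then I2, −78 → 0 °C
Reagents that add atoms: iodine, II
Why: Alkoxide-directed trans-hydroalumination puts aluminium on the alkyne carbon remote from the free hydroxyl in a five-membered alanate, and iododealumination with retention gives the Z-iodoalkene, which is the C4=C5 geometry of the target with iodine marking the future C3–C4 bond.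

Step 7
Reactants: 10 Z-iodo allylic alcohol
Product: 11 (Z)-3-iodo-4-[(triisopropylsilyl)oxy]but-2-enal
Conditions: MnO2, CH2Cl2, rt
Reagents that add atoms: none
Why: MnO2 oxidises the allylic alcohol to the enal on the oxide surface under neutral conditions that should leave the Z geometry intact.

Step 8
Reactants: 6 methyl ketone; 11 Z-iodo-enal
Product: 15 (2R,6S,7Z)-2,6-dihydroxy-8-iodo-1-[(4-methoxybenzyl)oxy]-2-methyl-9-[(triisopropylsilyl)oxy]non-7-en-4-one, via enol borinate 12 (not isolated), via boron aldolate 13 (not isolated), via trimethylsilyl aldol 14 (not isolated)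
Conditions: (+)-Ipc2BCl, Et3N, Et2O, 0 °C; 11, −78 → −20 °C; H2O2, MeOH, pH 7 buffer, 0 °C; then citric acid, MeOH, 0 °C
Reagents that add atoms: none
Why: Reagent-controlled boron aldol reaction in which the kinetic methyl-side enol borinate from (+)-Ipc2BCl adds through a cyclic six-membered transition state to the si face of the enal and sets C6 (S), the C10 silyl ether exerting little 1,5-bias, after which acidic methanol removes the tertiary TMS group.

Step 9
Reactants: 15 dihydroxy ketone; 16 diethylphosphonoacetic acid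
Product: 17 (2R,6S,7Z)-2-hydroxy-8-iodo-1-[(4-methoxybenzyl)oxy]-2-methyl-4-oxo-9-[(triisopropylsilyl)oxy]non-7-en-6-yl 2-(diethoxyphosphoryl)acetate
Conditions: DCC, DMAP (cat.), CH2Cl2, 0 °C
Reagents that add atoms: none
Why: Steglich esterification acylates the secondary allylic C6 hydroxyl while the tertiary C10 hydroxyl stays free, and the cold, weakly basic medium should avoid beta-elimination of the aldol.

Step 10
Reactants: 17 C6 phosphonoacetate of the C8 ketone
Product: 18 (2R,4S,6S,7Z)-2,4-dihydroxy-8-iodo-1-[(4-methoxybenzyl)oxy]-2-methyl-9-[(triisopropylsilyl)oxy]non-7-en-6-yl 2-(diethoxyphosphoryl)acetate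
Conditions: Me4NBH(OAc)3, MeCN/AcOH (1:1), −30 → −20 °C
Reagents that add atoms: none
Why: Evans–Saksena reduction in which the free tertiary C10 hydroxyl exchanges onto boron and delivers hydride intramolecularly through a chair transition state, setting C8 1,3-anti to O10 (8S) while the C6 ester is a spectator in the acidic medium.

Step 11
Reactants: 18 C8,C10-diol; 19 (R)-2-methylbutanoic acid
Product: 20 (2R,4S,6S,7Z)-6-{[(diethoxyphosphoryl)acetyl]oxy}-2-hydroxy-8-iodo-1-[(4-methoxybenzyl)oxy]-2-methyl-9-[(triisopropylsilyl)oxy]non-7-en-4-yl (2R)-2-methylbutanoate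
Conditions: DCC, DMAP (cat.), CH2Cl2, 0 °C → rt
Reagents that add atoms: none
Why: Steglich esterification of the secondary C8 hydroxyl (the tertiary C10 hydroxyl does not react) installs the side chain with its stereocentre taken from 19, low temperature limiting alpha-epimerisation of the activated acid.

Step 12
Reactants: 20 C8 ester with free C10 hydroxyl
Product: 21 (2R,4S,6S,7Z)-6-{[(diethoxyphosphoryl)acetyl]oxy}-8-iodo-1-[(4-methoxybenzyl)oxy]-2-methyl-2-[(triethylsilyl)oxy]-9-[(triisopropylsilyl)oxy]non-7-en-4-yl (2R)-2-methylbutanoate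
Conditions: TESOTf, 2,6-lutidine, CH2Cl2, −78 → 0 °C
Reagents that add atoms: triethylsilyl triflate, CC[Si](CC)(CC)OS(=O)(=O)C(F)(F)F
Why: Silyl triflate/lutidine silylation caps the hindered tertiary alcohol so that no O–H bond is offered to the carbenoid later.

Step 13
Reactants: 21 fully protected chain
Product: 22 (2R,4S,6S,7Z)-6-{[(diethoxyphosphoryl)acetyl]oxy}-1-hydroxy-8-iodo-2-methyl-2-[(triethylsilyl)oxy]-9-[(triisopropylsilyl)oxy]non-7-en-4-yl (2R)-2-methylbutanoate
Conditions: DDQ, CH2Cl2/pH 7 buffer, 0 °C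
Reagents that add atoms: none
Why: Oxidative PMB cleavage (single-electron oxidation of the anisyl ether and hydrolysis of the oxocarbenium ion) frees C1–OH without touching the silyl ethers, the esters or the iodoalkene.

Step 14
Reactants: 22 primary alcohol
Product: 23 (2R,4S,6S,7Z)-6-{[(diethoxyphosphoryl)acetyl]oxy}-8-iodo-2-methyl-1-oxo-2-[(triethylsilyl)oxy]-9-[(triisopropylsilyl)oxy]non-7-en-4-yl (2R)-2-methylbutanoate
Conditions: Dess–Martin periodinane, CH2Cl2, 0 °C → rt
Reagents that add atoms: none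
Why: Dess–Martin oxidation gives the C1 aldehyde, which is alpha-quaternary and so cannot enolise or epimerise.

Step 15
Reactants: 23 C1 aldehyde
Product: 24 (2E,4R,6S,8S,9Z)-8-{[(diethoxyphosphoryl)acetyl]oxy}-10-iodo-4-methyl-1-oxo-4-[(triethylsilyl)oxy]-11-[(triisopropylsilyl)oxy]undeca-2,9-dien-6-yl (2R)-2-methylbutanoate
Conditions: Ph3P=CHCHO, toluene, 80 °C
Reagents that add atoms: (triphenylphosphoranylidene)acetaldehyde, O=CC=P(c1ccccc1)(c1ccccc1)c1ccccc1
Why: Wittig olefination with the stabilised formylmethylene ylide gives the E-enal (C1=C2 and C3), stops after one homologation because the conjugated product is less electrophilic, and uses a ylide too weakly basic to deprotonate the phosphonoacetate.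

Step 16
Reactants: 24 iodoalkene enal
Product: 25 ten-membered C3 carbinol (6S,8S,10R; E-C1=C2; Z-C4=C5 with CH2OTIPS; C3 epimers; O6 phosphonoacetate; O8 (R)-2-methylbutanoate; C10 OTES)
Conditions: CrCl2, NiCl2 (cat.), DMSO/THF, rt, high dilution
Reagents that add atoms: none
Why: Nozaki–Hiyama–Kishi reaction in which zerovalent nickel (made from NiCl2 by divalent chromium) inserts into the C4–I bond and hands the alkenyl group, with its Z geometry, to trivalent chromium, whose 1,2-addition to the enal closes the ten-membered ring at C3–C4 under conditions inert to esters, silyl ethers and the phosphonoacetate.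

Step 17
Reactants: 25 macrocyclic carbinol
Product: 26 ten-membered C3 carbinol carrying the O6 diazo(diethoxyphosphoryl)acetate
Conditions: p-ABSA, DBU, MeCN, 0 °C
Reagents that add atoms: 4-acetamidobenzenesulfonyl azide, CC(=O)Nc1ccc(cc1)S(=O)(=O)N=[N+]=[N-]
Why: Regitz diazo transfer to the phosphonoacetate carbanion, placed before the oxidation so that no enone is present for that carbanion to attack in a Michael sense.

Step 18
Reactants: 26 diazo carbinol
Product: 27 ten-membered dienone O6 diazo(diethoxyphosphoryl)acetate (6S,8S,10R; C7H2)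
Conditions: MnO2, CH2Cl2, rt
Reagents that add atoms: none
Why: MnO2 oxidation of the doubly allylic alcohol gives the cross-conjugated dienone, and the acceptor-substituted diazo ester is stable to this oxidant.

Step 19
Reactants: 27 diazo dienone
Product: 28 trans-fused alpha-(diethoxyphosphoryl) gamma-lactone on the ten-membered dienone (6R,7R,8R,10R; C11 epimers)
Conditions: Rh2(OAc)4 (2–5 mol %), ClCH2CH2Cl, reflux, slow addition of 27
Reagents that add atoms: none
Why: The dirhodium tetraacetate catalyst (two divalent rhodium centres) takes N2 from the diazo carbon and leaves an electrophilic acceptor/acceptor carbenoid at C11, which inserts into a C7–H bond through a three-centre, hydride-transfer-like transition state with retention at C7. The closest known reaction is the dirhodium-catalysed 1,5 C–H insertion of secondary-alkyl diazo(phosphoryl)acetates to alpha-phosphono gamma-butyrolactones. The gamma-lactone ring C11–C12–O–C6–C7 closes in the 1,5 mode through a five-membered transition state that forms only the C7–C11 bond. C7 is set by which of its two hydrogens is replaced: with the carbocycle holding C5–C6–C7–C8 extended, only the hydrogen gauche to the C6–O bond is within reach, and replacing it gives the trans ring fusion of the target, while C11 forms as an epimer mixture that the next step erases. The step needs C7–H insertion to beat beta-lactone formation at C6–H, six-membered insertion at C8–H and addition to C4=C5; C6–H is allylic to the electron-poor enone and geminal to the acyloxy oxygen, C8–H is deactivated by its own acyloxy group, and C4=C5 is the electron-poor alpha,beta-bond of the dienone and a poor partner for an electrophilic carbenoid.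

Step 20
Reactants: 28 alpha-phosphono lactone
Product: 29 bis-silyl ether of the target (alpha-methylene lactone; C15 OTIPS; C10 OTES)
Conditions: K2CO3, aq. HCHO, THF, 0 °C → rt
Reagents that add atoms: formaldehyde, C=O
Why: Horner–Wadsworth–Emmons olefination of the alpha-phosphono lactone with formaldehyde under mild carbonate base creates C11=C13 and removes the C11 stereocentre, so both epimers converge.

Step 21
Reactants: 29 bis-silyl ether
Product: 30 CNP0232405.1
Conditions: HF·pyridine, pyridine, THF, 0 °C → rt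
Reagents that add atoms: none
Why: Buffered fluoride-mediated desilylation removes the primary TIPS and the tertiary TES ether under non-basic conditions that the dienone and the methylene lactone should tolerate.

**Compound list**

1 | (S)-2-methylglycidol, (S)-(2-methyloxiran-2-yl)methanol | OC[C@]1(C)OC1 | starting material
2 | (R)-2-{[(4-methoxybenzyl)oxy]methyl}-2-methyloxirane | COc1ccc(COC[C@]2(C)OC2)cc1 | intermediate
3 | (R)-1-[(4-methoxybenzyl)oxy]-2,4-dimethylpent-4-en-2-ol | COc1ccc(COC[C@](C)(O)CC(C)=C)cc1 | intermediate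
4 | (R)-1-[(4-methoxybenzyl)oxy]-2,4-dimethyl-2-[(trimethylsilyl)oxy]pent-4-ene | COc1ccc(COC[C@](C)(O[Si](C)(C)C)CC(C)=C)cc1 | intermediate
5 | ozonide of 4, 3-methyl-3-{(R)-3-[(4-methoxybenzyl)oxy]-2-methyl-2-[(trimethylsilyl)oxy]propyl}-1,2,4-trioxolane (ring carbon unassigned) | COc1ccc(COC[C@](C)(O[Si](C)(C)C)CC2(C)OCOO2)cc1 | intermediate (not isolated)
6 | (R)-5-[(4-methoxybenzyl)oxy]-4-methyl-4-[(trimethylsilyl)oxy]pentan-2-one | COc1ccc(COC[C@](C)(O[Si](C)(C)C)CC(C)=O)cc1 | intermediate
7 | but-2-yne-1,4-diol | OCC#CCO | starting material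
8 | 4-[(triisopropylsilyl)oxy]but-2-yn-1-ol | OCC#CCO[Si](C(C)C)(C(C)C)C(C)C | intermediate
9 | cyclic alkenylalanate, sodium 2,2-bis(2-methoxyethoxy)-3-{[(triisopropylsilyl)oxy]methyl}-2,5-dihydro-1,2-oxaaluminol-2-uide | [Na+].COCCO[Al-]1(OCCOC)OCC=C1CO[Si](C(C)C)(C(C)C)C(C)C | intermediate (not isolated)
10 | (Z)-3-iodo-4-[(triisopropylsilyl)oxy]but-2-en-1-ol | OC/C=C(\I)CO[Si](C(C)C)(C(C)C)C(C)C | intermediate
11 | (Z)-3-iodo-4-[(triisopropylsilyl)oxy]but-2-enal | O=C/C=C(\I)CO[Si](C(C)C)(C(C)C)C(C)C | intermediate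
12 | enol borinate of 6, methyl-side O-bis(isopinocampheyl)boron enolate (Ipc from (−)-alpha-pinene) | COc1ccc(COC[C@](C)(O[Si](C)(C)C)CC(=C)OB([C@H]2C[C@H]3C[C@@H]([C@@H]2C)C3(C)C)[C@H]2C[C@H]3C[C@@H]([C@@H]2C)C3(C)C)cc1 | intermediate (not isolated)
13 | boron aldolate, (6S)-O-bis(isopinocampheyl)boryl derivative of 14 | COc1ccc(COC[C@](C)(O[Si](C)(C)C)CC(=O)C[C@H](OB([C@H]2C[C@H]3C[C@@H]([C@@H]2C)C3(C)C)[C@H]2C[C@H]3C[C@@H]([C@@H]2C)C3(C)C)/C=C(\I)CO[Si](C(C)C)(C(C)C)C(C)C)cc1 | intermediate (not isolated)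
14 | trimethylsilyl aldol, (2R,6S,7Z)-6-hydroxy-8-iodo-1-[(4-methoxybenzyl)oxy]-2-methyl-2-[(trimethylsilyl)oxy]-9-[(triisopropylsilyl)oxy]non-7-en-4-one | COc1ccc(COC[C@](C)(O[Si](C)(C)C)CC(=O)C[C@H](O)/C=C(\I)CO[Si](C(C)C)(C(C)C)C(C)C)cc1 | intermediate (not isolated)
15 | (2R,6S,7Z)-2,6-dihydroxy-8-iodo-1-[(4-methoxybenzyl)oxy]-2-methyl-9-[(triisopropylsilyl)oxy]non-7-en-4-one (C6–OH, C8 ketone, C10–OH) | COc1ccc(COC[C@](C)(O)CC(=O)C[C@H](O)/C=C(\I)CO[Si](C(C)C)(C(C)C)C(C)C)cc1 | intermediate
16 | diethylphosphonoacetic acid | OC(=O)CP(=O)(OCC)OCC | starting material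
17 | (2R,6S,7Z)-2-hydroxy-8-iodo-1-[(4-methoxybenzyl)oxy]-2-methyl-4-oxo-9-[(triisopropylsilyl)oxy]non-7-en-6-yl 2-(diethoxyphosphoryl)acetate | COc1ccc(COC[C@](C)(O)CC(=O)C[C@H](OC(=O)CP(=O)(OCC)OCC)/C=C(\I)CO[Si](C(C)C)(C(C)C)C(C)C)cc1 | intermediate
18 | (2R,4S,6S,7Z)-2,4-dihydroxy-8-iodo-1-[(4-methoxybenzyl)oxy]-2-methyl-9-[(triisopropylsilyl)oxy]non-7-en-6-yl 2-(diethoxyphosphoryl)acetate | COc1ccc(COC[C@](C)(O)C[C@@H](O)C[C@H](OC(=O)CP(=O)(OCC)OCC)/C=C(\I)CO[Si](C(C)C)(C(C)C)C(C)C)cc1 | intermediate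
19 | (R)-2-methylbutanoic acid | CC[C@@H](C)C(=O)O | starting material
20 | (2R,4S,6S,7Z)-6-{[(diethoxyphosphoryl)acetyl]oxy}-2-hydroxy-8-iodo-1-[(4-methoxybenzyl)oxy]-2-methyl-9-[(triisopropylsilyl)oxy]non-7-en-4-yl (2R)-2-methylbutanoate | COc1ccc(COC[C@](C)(O)C[C@@H](OC(=O)[C@H](C)CC)C[C@H](OC(=O)CP(=O)(OCC)OCC)/C=C(\I)CO[Si](C(C)C)(C(C)C)C(C)C)cc1 | intermediate
21 | (2R,4S,6S,7Z)-6-{[(diethoxyphosphoryl)acetyl]oxy}-8-iodo-1-[(4-methoxybenzyl)oxy]-2-methyl-2-[(triethylsilyl)oxy]-9-[(triisopropylsilyl)oxy]non-7-en-4-yl (2R)-2-methylbutanoate | COc1ccc(COC[C@](C)(O[Si](CC)(CC)CC)C[C@@H](OC(=O)[C@H](C)CC)C[C@H](OC(=O)CP(=O)(OCC)OCC)/C=C(\I)CO[Si](C(C)C)(C(C)C)C(C)C)cc1 | intermediate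
22 | (2R,4S,6S,7Z)-6-{[(diethoxyphosphoryl)acetyl]oxy}-1-hydroxy-8-iodo-2-methyl-2-[(triethylsilyl)oxy]-9-[(triisopropylsilyl)oxy]non-7-en-4-yl (2R)-2-methylbutanoate | OC[C@](C)(O[Si](CC)(CC)CC)C[C@@H](OC(=O)[C@H](C)CC)C[C@H](OC(=O)CP(=O)(OCC)OCC)/C=C(\I)CO[Si](C(C)C)(C(C)C)C(C)C | intermediate
23 | (2R,4S,6S,7Z)-6-{[(diethoxyphosphoryl)acetyl]oxy}-8-iodo-2-methyl-1-oxo-2-[(triethylsilyl)oxy]-9-[(triisopropylsilyl)oxy]non-7-en-4-yl (2R)-2-methylbutanoate | O=C[C@](C)(O[Si](CC)(CC)CC)C[C@@H](OC(=O)[C@H](C)CC)C[C@H](OC(=O)CP(=O)(OCC)OCC)/C=C(\I)CO[Si](C(C)C)(C(C)C)C(C)C | intermediate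
24 | (2E,4R,6S,8S,9Z)-8-{[(diethoxyphosphoryl)acetyl]oxy}-10-iodo-4-methyl-1-oxo-4-[(triethylsilyl)oxy]-11-[(triisopropylsilyl)oxy]undeca-2,9-dien-6-yl (2R)-2-methylbutanoate | O=C/C=C/[C@](C)(O[Si](CC)(CC)CC)C[C@@H](OC(=O)[C@H](C)CC)C[C@H](OC(=O)CP(=O)(OCC)OCC)/C=C(\I)CO[Si](C(C)C)(C(C)C)C(C)C | intermediate
25 | ten-membered C3 carbinol: ring C1–C10, E-C1=C2, C3–OH (both epimers), Z-C4=C5 with C15H2OTIPS, (6S)-O-(diethoxyphosphoryl)acetate, C7H2, (8S)-O-(R)-2-methylbutanoate, (10R)-methyl and OTES | CCOP(=O)(OCC)CC(=O)O[C@@H]1/C=C(/CO[Si](C(C)C)(C(C)C)C(C)C)C(O)/C=C/[C@](C)(O[Si](CC)(CC)CC)C[C@@H](OC(=O)[C@H](C)CC)C1 | intermediate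
26 | as 25 with the O6 ester converted to diazo(diethoxyphosphoryl)acetate | CCOP(=O)(OCC)C(=[N+]=[N-])C(=O)O[C@@H]1/C=C(/CO[Si](C(C)C)(C(C)C)C(C)C)C(O)/C=C/[C@](C)(O[Si](CC)(CC)CC)C[C@@H](OC(=O)[C@H](C)CC)C1 | intermediate
27 | ten-membered dienone (C3 ketone) with (6S)-O-diazo(diethoxyphosphoryl)acetate, C7H2, (8S)-O-(R)-2-methylbutanoate, (10R)-OTES, C15-OTIPS | CCOP(=O)(OCC)C(=[N+]=[N-])C(=O)O[C@@H]1/C=C(/CO[Si](C(C)C)(C(C)C)C(C)C)C(=O)/C=C/[C@](C)(O[Si](CC)(CC)CC)C[C@@H](OC(=O)[C@H](C)CC)C1 | intermediate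
28 | trans-fused 12,6-lactone with C11 diethoxyphosphoryl group on the dienone (6R,7R,8R,10R; C11 epimers; the S-to-R change at C6 and C8 is formal) | CCOP(=O)(OCC)C1C(=O)O[C@@H]2/C=C(/CO[Si](C(C)C)(C(C)C)C(C)C)C(=O)/C=C/[C@](C)(O[Si](CC)(CC)CC)C[C@@H](OC(=O)[C@H](C)CC)[C@@H]12 | intermediate
29 | 15-O-TIPS, 10-O-TES ether of the target (alpha-methylene lactone) | C=C1C(=O)O[C@@H]2/C=C(/CO[Si](C(C)C)(C(C)C)C(C)C)C(=O)/C=C/[C@](C)(O[Si](CC)(CC)CC)C[C@@H](OC(=O)[C@H](C)CC)[C@@H]12 | intermediate
30 | CNP0232405.1, (6R,7R,8R,10R)-10,15-dihydroxy-3-oxo-8-[(R)-2-methylbutanoyloxy]germacra-1(E),4(Z),11(13)-trien-12,6-olide | C=C1C(=O)O[C@@H]2/C=C(/CO)C(=O)/C=C/[C@](C)(O)C[C@@H](OC(=O)[C@H](C)CC)[C@@H]12 | target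

**Totals**

Total step count: 21. Longest linear sequence: 18 steps (steps 1–4 and 8–21, from 1 to 30); the iodo-enal branch (steps 5–7) joins at step 8.

**Steps most likely to fail**

Step 19. The carbenoid may be diverted: it may add across C4=C5, insert into the C6–H bond to a beta-lactone, or replace the other C7 hydrogen and give the cis ring fusion if the carbocycle does not hold C5–C6–C7–C8 extended. The fallback forms the lactone on the open chain, where a 4,5-trans gamma-lactone is the usual result of insertion next to a secondary ester, and closes the carbocycle afterwards. It sets out from 21 and comes back at 28. Diazo transfer to 21 (p-ABSA, DBU) gives the open-chain diazo ester F1. Rh2(OAc)4 in hot ClCH2CH2Cl gives the open-chain trans-4,5-disubstituted alpha-phosphono lactone F2; the iodoalkene is then the only pi-bond near the carbenoid. DDQ gives the primary alcohol F3, Dess–Martin oxidation the aldehyde F4, and the formylmethylene Wittig reagent the E-enal F5. CrCl2/NiCl2 ring closure at C3–C4 gives the lactone-bearing macrocyclic carbinol F6, and MnO2 oxidation of F6 gives 28.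

Step 16. The alkenylchromium may fail to reach the enal across the strained ten-membered transition state, so that intermolecular coupling or simple loss of iodine takes over. The fallback makes C3 from carbon monoxide and closes the ring by a carbonylative Stille coupling. It sets out from 23 and comes back at 27. Takai-type olefination of 23 with Bu3SnCHBr2, nickel-free CrCl2 and LiI gives the E-alkenylstannane F7. Pd(PPh3)4 (zerovalent palladium) under CO at high dilution joins C4 and C2 through a new carbonyl and gives the macrocyclic dienone phosphonoacetate F8. Diazo transfer (p-ABSA, DBU, short time at low temperature) then gives 27.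

Step 8. The chiral boron enolate may discriminate the two aldehyde faces poorly, since methyl-ketone aldols are the least selective of this class, leaving much of the C6 epimer. The fallback replaces the aldol by an alkyne addition used as an aldol surrogate. It sets out from 2 and 11 and comes back at 15. Lithium acetylide–ethylenediamine opens 2 at the CH2 and gives the terminal alkyne F9. Enantioselective zinc alkynylation of 11 (Me2Zn with the ProPhenol ligand enantiomer that delivers the alkynyl group to the si face) gives the propargylic alcohol F10. Ruthenium-catalysed trans-hydrosilylation ([Cp*Ru(MeCN)3]PF6, (EtO)3SiH) puts silicon on the alkyne carbon remote from the C6 hydroxyl and gives the Z-alkenylsilane F11. Tamao–Fleming oxidation (H2O2, KF, KHCO3) converts F11 into the C8 ketone 15.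

**Further compounds**

F1 | step 19 | open-chain diazo ester, 21 with the O6 ester as diazo(diethoxyphosphoryl)acetate | COc1ccc(COC[C@](C)(O[Si](CC)(CC)CC)C[C@@H](OC(=O)[C@H](C)CC)C[C@H](OC(=O)C(=[N+]=[N-])P(=O)(OCC)OCC)/C=C(\I)CO[Si](C(C)C)(C(C)C)C(C)C)cc1
F2 | step 19 | open-chain trans-4,5-disubstituted alpha-phosphono gamma-lactone, PMB ether (C11 epimers) | COc1ccc(COC[C@](C)(O[Si](CC)(CC)CC)C[C@@H](OC(=O)[C@H](C)CC)[C@H]2C(P(=O)(OCC)OCC)C(=O)O[C@@H]2/C=C(\I)CO[Si](C(C)C)(C(C)C)C(C)C)cc1
F3 | step 19 | open-chain lactone, C1 primary alcohol | OC[C@](C)(O[Si](CC)(CC)CC)C[C@@H](OC(=O)[C@H](C)CC)[C@H]1C(P(=O)(OCC)OCC)C(=O)O[C@@H]1/C=C(\I)CO[Si](C(C)C)(C(C)C)C(C)C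
F4 | step 19 | open-chain lactone, C1 aldehyde | O=C[C@](C)(O[Si](CC)(CC)CC)C[C@@H](OC(=O)[C@H](C)CC)[C@H]1C(P(=O)(OCC)OCC)C(=O)O[C@@H]1/C=C(\I)CO[Si](C(C)C)(C(C)C)C(C)C
F5 | step 19 | open-chain lactone, E-enal (C1=C2, C3 aldehyde) | O=C/C=C/[C@](C)(O[Si](CC)(CC)CC)C[C@@H](OC(=O)[C@H](C)CC)[C@H]1C(P(=O)(OCC)OCC)C(=O)O[C@@H]1/C=C(\I)CO[Si](C(C)C)(C(C)C)C(C)C
F6 | step 19 | lactone-bearing ten-membered C3 carbinol (C3 and C11 epimers) | CCOP(=O)(OCC)C1C(=O)O[C@@H]2/C=C(/CO[Si](C(C)C)(C(C)C)C(C)C)C(O)/C=C/[C@](C)(O[Si](CC)(CC)CC)C[C@@H](OC(=O)[C@H](C)CC)[C@@H]12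
F7 | step 16 | open-chain E-alkenyl tributylstannane (C2 stannylated) with the C4 iodoalkene | CCCC[Sn](CCCC)(CCCC)/C=C/[C@](C)(O[Si](CC)(CC)CC)C[C@@H](OC(=O)[C@H](C)CC)C[C@H](OC(=O)CP(=O)(OCC)OCC)/C=C(\I)CO[Si](C(C)C)(C(C)C)C(C)C
F8 | step 16 | ten-membered dienone with the O6 (diethoxyphosphoryl)acetate | CCOP(=O)(OCC)CC(=O)O[C@@H]1/C=C(/CO[Si](C(C)C)(C(C)C)C(C)C)C(=O)/C=C/[C@](C)(O[Si](CC)(CC)CC)C[C@@H](OC(=O)[C@H](C)CC)C1
F9 | step 8 | (R)-1-[(4-methoxybenzyl)oxy]-2-methylpent-4-yn-2-ol | COc1ccc(COC[C@](C)(O)CC#C)cc1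
F10 | step 8 | (2R,6R,7Z)-8-iodo-1-[(4-methoxybenzyl)oxy]-2-methyl-9-[(triisopropylsilyl)oxy]non-7-en-4-yne-2,6-diol (same spatial arrangement at C6 as in 15) | COc1ccc(COC[C@](C)(O)CC#C[C@H](O)/C=C(\I)CO[Si](C(C)C)(C(C)C)C(C)C)cc1
F11 | step 8 | Z-alkenyl(triethoxy)silane, silicon on C8, C7=C8 alkene | COc1ccc(COC[C@](C)(O)C/C(=C/[C@H](O)/C=C(\I)CO[Si](C(C)C)(C(C)C)C(C)C)[Si](OCC)(OCC)OCC)cc1
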